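**Plan**

1. Germacrane numbering (C1=C10–C9–C8–C7–C6–C5=C4–C3–C2; C14 on C10, C15 on C4, lactone O on C8, C11–C13 on C7). The retrosynthesis removes the O15 acyl group and C13, then re-joins the two ring alkenes, which are 1,5-related through C2–C3, as the σ-bonds C1–C4 and C5–C10. This gives a cyclohexane (C5–C10) fused to a bicyclo[2.2.0]hexane (C1–C4, C5, C10).
2. That 6-4-4 tricycle is cut at C4–C5 and C1–C10 into a C5=C10 cyclohexenone (ketone at C6, C14 on C10) and a cyclobut-1-enecarboxylate (C1–C4, C15); C7–C11 is cut last.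
3. Forward: shikimic acid gives the enone; the [2+2] photocycloaddition closes the central cyclobutane; C11–C12 is alkylated onto C7 and the C6 oxygen leaves through an enol triflate; the γ-lactone is closed on the tricycle; heat opens the ten-membered ring; methylenation, O15 acylation and desilylation finish.
4. Stereochemistry: C8 comes from C5 of shikimic acid and is inverted (Mitsunobu) after the photo step, so that O8 ends on the cyclobutane face. C7 comes from a hydroxyl-directed hydrogenation (C11 trans to O8). The acyl centre comes from the (S)-Roche ester.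
5. Alkene geometry: the trans lactone holds ring C5–C10 in the chair that puts C9 axial and C6 equatorial on the intermediate cyclohexane-1,4-diyl, which should give ring-cis C1=C10 and ring-trans C4=C5.

Key step: step 10

Convention: germacrane numbering is used for all intermediates. On ring C5–C10 of the tricycles, β is the face carrying the cyclobutane bonds C5–C4 and C10–C1; α is the face of H5 and C14.

Assumption: the cyclobutene adds to the enone face opposite the C8 silyloxy group, as is usual for 5-substituted cyclohexenones; the other facial adduct is separated after step 10 and not carried on.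

Remark: a radical, cation or carbanion at C6 would open or rearrange the adjacent strained cyclobutane, so C6 is deoxygenated through an enol triflate and a hydrogenation.

Step 1
Reactants: 1 (−)-shikimic acid
Product: 3 methyl 3,4-O-isopropylideneshikimate, via methyl shikimate 2 (not isolated)
Conditions: MeOH, CSA (cat.), reflux; evaporate; 2,2-dimethoxypropane, acetone, CSA (cat.), rt
Reagents that add atoms: methanol, CO; 2,2-dimethoxypropane, COC(C)(C)OC
Why: Fischer esterification followed by thermodynamic ketalisation of the only cis-1,2-diol (O3/O4) leaves the C5 hydroxyl free and touches no stereocentre.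

Step 2
Reactants: 3 methyl 3,4-O-isopropylideneshikimate
Product: 4 methyl 5-O-(tert-butyldimethylsilyl)-3,4-O-isopropylideneshikimate
Conditions: TBSCl, imidazole, DMF, rt
Reagents that add atoms: tert-butyldimethylsilyl chloride, CC(C)(C)[Si](C)(C)Cl
Why: Standard silylation of the single free secondary alcohol (the future O8).

Step 3
Reactants: 4 methyl 5-O-TBS-3,4-O-isopropylideneshikimate
Product: 5 primary allylic alcohol (CO2Me of 4 reduced to CH2OH, the future C14)
Conditions: DIBAL-H, CH2Cl2, −78 °C; Rochelle salt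
Reagents that add atoms: none
Why: DIBAL-H reduces the conjugated ester by 1,2-addition to the allylic alcohol and leaves the ketal and silyl ether intact.

Step 4
Reactants: 5 primary allylic alcohol
Product: 6 tert-butyldiphenylsilyl ether of 5
Conditions: TBDPSCl, imidazole, DMF, rt
Reagents that add atoms: tert-butyldiphenylsilyl chloride, CC(C)(C)[Si](Cl)(c1ccccc1)c1ccccc1
Why: Silylation of the primary alcohol with an acid-stable group that has to survive until the last step.

Step 5
Reactants: 6 TBDPS ether
Product: 7 (1R,2R,6R)-6-(tert-butyldimethylsilyloxy)-4-(tert-butyldiphenylsilyloxymethyl)cyclohex-3-ene-1,2-diol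
Conditions: CuCl2·2H2O, MeCN, 0 °C to rt
Reagents that add atoms: none
Why: Lewis-acid-assisted hydrolysis should cleave the allylic isopropylidene ketal faster than the secondary TBS or the primary TBDPS ether.

Step 6
Reactants: 7 diol
Product: 8 (5R,6S)-5-(tert-butyldimethylsilyloxy)-6-hydroxy-3-(tert-butyldiphenylsilyloxymethyl)cyclohex-2-en-1-one
Conditions: activated MnO2, CH2Cl2, rt
Reagents that add atoms: none
Why: Manganese dioxide oxidises the allylic alcohol (future C6) selectively over the saturated one (future C7), giving the enone.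

Step 7
Reactants: 8 α′-hydroxy enone
Product: 9 (R)-5-(tert-butyldimethylsilyloxy)-3-(tert-butyldiphenylsilyloxymethyl)cyclohex-2-en-1-one
Conditions: SmI2, THF–MeOH, −78 °C
Reagents that add atoms: none
Why: SmI2 reduction of an α-hydroxy ketone (ketyl, loss of hydroxide, protonation of the samarium enolate) removes the C7 oxygen, and the cold protic medium should protonate the enolate before the β-silyloxy group can be lost.

Step 8
Reactants: 10 ethyl 1-bromocyclobutane-1-carboxylate
Product: 11 cyclobut-1-ene-1-carboxylic acid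
Conditions: KOH, toluene, reflux; aq. HCl
Reagents that add atoms: potassium hydroxide, [K+].[OH-]
Why: Hydroxide saponifies the ester and E2 loss of HBr from the tertiary α-bromide gives the conjugated cyclobutene acid, a known preparation.

Step 9
Reactants: 11 cyclobut-1-ene-1-carboxylic acid
Product: 12 tert-butyl cyclobut-1-ene-1-carboxylate
Conditions: tert-butyl 2,2,2-trichloroacetimidate, BF3·OEt2 (cat.), CH2Cl2–cyclohexane, rt; BHT, used fresh
Reagents that add atoms: tert-butyl 2,2,2-trichloroacetimidate, CC(C)(C)OC(=N)C(Cl)(Cl)Cl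
Why: Acid-catalysed O-alkylation with the imidate makes the tert-butyl ester without exposing the polymerisation-prone acrylate to base or nucleophiles.

Step 10
Reactants: 9 (R)-enone; 12 tert-butyl cyclobut-1-ene-1-carboxylate
Product: 13 cis-anti-cis 6-4-4 tricyclic keto ester (C6 ketone, 8α-OTBS, C10–CH2OTBDPS, C4–CO2tBu; cyclobutane on the face opposite OTBS)
Conditions: hν (Hg lamp, uranium-glass filter, λ > 340 nm), 12 (5 equiv), CH2Cl2, −20 °C; basic Al2O3 work-up
Reagents that add atoms: none
Why: Excitation of 9 and intersystem crossing give the twisted enone triplet, which adds to the strained, electron-poor alkene of 12 to form a triplet 1,4-diradical that closes after spin inversion; the closest known reaction type is the intermolecular [2+2] photocycloaddition of 3-substituted cyclohexenones with alkyl cyclobut-1-enecarboxylates. The one new ring, the central cyclobutane C5–C10–C1–C4, closes by recombination of that diradical, forming C4–C5 and C1–C10. C5 and C10 end cis because a trans-fused cyclohexanone–cyclobutane is strained and epimerises at C5 on basic alumina; C1 and C4 are cis because both belong to the cyclobutene ring; the anti arrangement of the outer rings follows from approach with the C2–C3 bridge turned away from the six-membered ring; the face is set by C8, the new axial bond at C10 forming trans to the equatorial OTBS. The step needs head-to-head regiochemistry, which the ester secures because the acceptor-bearing alkene carbon C4 bonds to the enone α-carbon C5, and it needs anti facial selectivity, which the C8 stereocentre supplies. Excess 12 and long-wavelength light suppress enone dimerisation.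

Step 11
Reactants: 13 tricyclic keto ester
Product: 14 C7-alkylated keto diester (CH2CO2tBu on C7, drawn 7β, trans to OTBS)
Conditions: LDA, THF, −78 °C; tert-butyl bromoacetate, DMPU, −78 to −40 °C
Reagents that add atoms: tert-butyl bromoacetate, CC(C)(C)OC(=O)CBr
Why: Kinetic deprotonation occurs at the C7 methylene (the other α-position is the hindered cyclobutane methine C5) and the lithium enolate is alkylated by the reactive α-bromo ester; the equatorial C8–O bond lies near the nodal plane of the enolate, which retards E1cB loss of silanolate, and the C7 configuration is of no consequence because C7 becomes sp2 in step 12.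

Step 12
Reactants: 14 C7-alkylated keto diester
Product: 15 enol triflate (C6(OTf)=C7)
Conditions: KHMDS, THF, −78 °C; N-(5-chloropyridin-2-yl)triflimide (Comins' reagent)
Reagents that add atoms: N-(5-chloropyridin-2-yl)-1,1,1-trifluoro-N-(trifluoromethylsulfonyl)methanesulfonamide, Clc1ccc(nc1)N(S(=O)(=O)C(F)(F)F)S(=O)(=O)C(F)(F)F
Why: The ketone is deprotonated at C7 in preference to the less acidic ester methylene and the strained C5 position, and O-sulfonylation of the potassium enolate gives the enol triflate.

Step 13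
Reactants: 15 enol triflate
Product: 16 C6=C7 alkene (C7–CH2CO2tBu, 8α-OTBS)
Conditions: Pd(OAc)2 (cat.), PPh3, Bu3N, HCO2H, DMF, 60 °C
Reagents that add atoms: none
Why: Palladium-catalysed formate reduction of the enol triflate (oxidative addition, formate-to-hydride exchange, reductive elimination) replaces the C6 oxygen by hydrogen without a radical, cation or carbanion at C6.

Step 14
Reactants: 16 allylic silyl ether
Product: 17 8α-allylic alcohol
Conditions: HF·pyridine, pyridine, THF, 0 °C
Reagents that add atoms: none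
Why: Buffered HF·pyridine cleaves the secondary allylic TBS ether much faster than the neopentyl TBDPS ether and leaves the tert-butyl esters.

Step 15
Reactants: 17 8α-allylic alcohol
Product: 18 8β-(4-nitrobenzoate)
Conditions: 4-nitrobenzoic acid, PPh3, DIAD, toluene, 0 °C to rt
Reagents that add atoms: 4-nitrobenzoic acid, OC(=O)c1ccc(cc1)[N+](=O)[O-]
Why: Mitsunobu esterification displaces the activated allylic C8 oxygen with inversion (SN2), turning the shikimate-derived 8α configuration into 8β, which is the (8S) configuration of the target and places O8 on the cyclobutane face.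

Step 16
Reactants: 18 8β-(4-nitrobenzoate)
Product: 19 8β-allylic alcohol
Conditions: K2CO3, MeOH, 0 °C
Reagents that add atoms: none
Why: Mild methanolysis removes the electron-poor aryl ester and leaves both tert-butyl esters.

Step 17
Reactants: 19 8β-allylic alcohol
Product: 20 saturated 8β-hydroxy di-tert-butyl ester (C7 side chain α, trans to OH; C6 now CH2)
Conditions: [Ir(cod)(PCy3)(py)]PF6 (cat.), H2 (1 atm), CH2Cl2, rt
Reagents that add atoms: none
Why: Crabtree's catalyst binds the C8 hydroxyl and delivers H2 to the same (β) face of the trisubstituted C6=C7 bond (hydroxyl-directed hydrogenation), so H7 ends cis and the C7 side chain trans to O8, which sets (7R).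

Step 18
Reactants: 20 hydroxy di-tert-butyl ester
Product: 22 trans-fused C12→O8 γ-lactone carrying the C4 carboxylic acid, via hydroxy diacid 21 (not isolated)
Conditions: TFA, CH2Cl2, 0 °C to rt; then toluene, 60 °C
Reagents that add atoms: none
Why: Acidolysis (loss of tert-butyl cation) unmasks both acids, and the C12 acid lactonises onto the trans-disposed C8 hydroxyl under the same acid with retention at C7 and C8.

Step 19
Reactants: 22 lactone acid
Product: 23 trans-fused lactone with C4–CH2OH (the C15 alcohol)
Conditions: BH3·THF, THF, 0 °C to rt; MeOH, then aq. work-up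
Reagents that add atoms: none
Why: Borane reduces a free carboxylic acid much faster than a lactone, giving the neopentyl C15 alcohol while the molecule is still free of alkenes.

Step 20
Reactants: 23 tricyclic lactone alcohol
Product: 24 (1(10)E,4Z,7R,8S)-14-(tert-butyldiphenylsilyloxy)-15-hydroxygermacra-1(10),4-dien-12,8-olide (ring-cis C1=C10, ring-trans C4=C5)
Conditions: toluene (degassed, BHT), sealed tube, 200 °C
Reagents that add atoms: none
Why: Thermal [σ2s+σ2a] cycloreversion of the bicyclo[2.2.0]hexane, known for 6-4-4 photoadducts, breaks C1–C4 to a cyclohexane-1,4-diyl and then C5–C10; the trans lactone holds ring C5–C10 in the chair with the C7 and C8 substituents equatorial, which places C9 axial and C6 equatorial on the diyl chair, so C1=C10 should form ring-cis and C4=C5 ring-trans while C7 and C8 are untouched.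

Step 21
Reactants: 24 diene lactone
Product: 27 (1(10)E,4Z,7R,8S)-14-(tert-butyldiphenylsilyloxy)-15-hydroxygermacra-1(10),4,11(13)-trien-12,8-olide, via Mannich base 25 (not isolated), via methiodide 26 (not isolated)
Conditions: LDA (2.5 equiv), THF, −78 °C; Me2N=CH2 I, −78 to 0 °C; MeI, MeOH, rt; aq. NaHCO3, EtOAc
Reagents that add atoms: N,N-dimethylmethyleneiminium iodide (Eschenmoser's salt), C[N+](C)=C.[I-]
Why: The lactone enolate (the extra base covers the C15 alkoxide) undergoes a Mannich reaction with Eschenmoser's salt, and quaternisation followed by E1cB loss of trimethylamine gives the exocyclic methylene, in which C11 is not stereogenic.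

Step 22
Reactants: 28 methyl (S)-3-hydroxy-2-methylpropanoate
Product: 29 methyl (S)-3-(tert-butyldimethylsilyloxy)-2-methylpropanoate
Conditions: TBSCl, imidazole, CH2Cl2, rt
Reagents that add atoms: tert-butyldimethylsilyl chloride, CC(C)(C)[Si](C)(C)Cl
Why: Standard silylation of the primary alcohol of the Roche ester.

Step 23
Reactants: 29 silylated Roche ester
Product: 30 (S)-3-(tert-butyldimethylsilyloxy)-2-methylpropanoic acid
Conditions: LiOH, THF–H2O, 0 °C; aq. HCl to pH 4
Reagents that add atoms: lithium hydroxide, [Li+].[OH-]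
Why: Cold lithium hydroxide hydrolysis gives the acid without epimerising the α-methyl centre, as is routine for Roche-ester derivatives.

Step 24
Reactants: 27 α-methylene lactone alcohol; 30 (S)-acid
Product: 31 bis-silyl ether of the target (O14–TBDPS, side-chain O–TBS)
Conditions: EDC·HCl, DMAP (cat.), CH2Cl2, 0 °C to rt
Reagents that add atoms: none
Why: Carbodiimide/DMAP (Steglich) esterification of the primary allylic C15 alcohol proceeds under near-neutral conditions that the α-methylene lactone and the α-stereocentre of the acid tolerate.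

Step 25
Reactants: 31 bis-silyl ether
Product: 32 CNP0241696.1, (1(10)E,4Z,7R,8S)-14-hydroxy-15-[(S)-3-hydroxy-2-methylpropanoyloxy]germacra-1(10),4,11(13)-trien-12,8-olide
Conditions: HF·pyridine, pyridine, THF, 0 °C to rt
Reagents that add atoms: none
Why: Fluoride cleaves both silyl ethers under mildly acidic conditions that spare the α-methylene lactone, the allylic ester and the β-hydroxy ester.

**Compound list**

1 | (−)-shikimic acid, (3R,4S,5R)-3,4,5-trihydroxycyclohex-1-ene-1-carboxylic acid | C1[C@H]([C@@H]([C@@H](C=C1C(=O)O)O)O)O | starting material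
2 | methyl shikimate | C1[C@H]([C@@H]([C@@H](C=C1C(=O)OC)O)O)O | intermediate
3 | methyl 3,4-O-isopropylideneshikimate, methyl (3aR,7R,7aS)-7-hydroxy-2,2-dimethyl-3a,6,7,7a-tetrahydro-1,3-benzodioxole-5-carboxylate | C1[C@H]([C@H]2[C@@H](C=C1C(=O)OC)OC(C)(C)O2)O | intermediate
4 | methyl 5-O-(tert-butyldimethylsilyl)-3,4-O-isopropylideneshikimate | C1[C@H]([C@H]2[C@@H](C=C1C(=O)OC)OC(C)(C)O2)O[Si](C)(C)C(C)(C)C | intermediate
5 | primary allylic alcohol from 4 (CO2Me reduced to CH2OH, shikimate configuration unchanged) | C1[C@H]([C@H]2[C@@H](C=C1CO)OC(C)(C)O2)O[Si](C)(C)C(C)(C)C | intermediate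
6 | tert-butyldiphenylsilyl ether of 5 | C1[C@H]([C@H]2[C@@H](C=C1CO[Si](c3ccccc3)(c4ccccc4)C(C)(C)C)OC(C)(C)O2)O[Si](C)(C)C(C)(C)C | intermediate
7 | (1R,2R,6R)-6-(tert-butyldimethylsilyloxy)-4-(tert-butyldiphenylsilyloxymethyl)cyclohex-3-ene-1,2-diol | C1[C@H]([C@@H]([C@@H](C=C1CO[Si](c2ccccc2)(c3ccccc3)C(C)(C)C)O)O)O[Si](C)(C)C(C)(C)C | intermediate
8 | (5R,6S)-5-(tert-butyldimethylsilyloxy)-6-hydroxy-3-(tert-butyldiphenylsilyloxymethyl)cyclohex-2-en-1-one | C1[C@H]([C@@H](C(=O)C=C1CO[Si](c2ccccc2)(c3ccccc3)C(C)(C)C)O)O[Si](C)(C)C(C)(C)C | intermediate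
9 | (R)-5-(tert-butyldimethylsilyloxy)-3-(tert-butyldiphenylsilyloxymethyl)cyclohex-2-en-1-one | O=C1C[C@H](O[Si](C)(C)C(C)(C)C)CC(CO[Si](c2ccccc2)(c3ccccc3)C(C)(C)C)=C1 | intermediate
10 | ethyl 1-bromocyclobutane-1-carboxylate | CCOC(=O)C1(Br)CCC1 | starting material
11 | cyclobut-1-ene-1-carboxylic acid | OC(=O)C1=CCC1 | intermediate
12 | tert-butyl cyclobut-1-ene-1-carboxylate | CC(C)(C)OC(=O)C1=CCC1 | intermediate
13 | cis-anti-cis 6-4-4 keto ester (tricyclo[4.4.0.0^2,5]decane skeleton): C6 ketone, 8α-OTBS, C10–CH2OTBDPS, C4–CO2tBu, cyclobutane β | O=C1C[C@H](O[Si](C)(C)C(C)(C)C)C[C@@]2(CO[Si](c4ccccc4)(c5ccccc5)C(C)(C)C)[C@@H]3CC[C@]3(C(=O)OC(C)(C)C)[C@@H]12 | intermediate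
14 | 13 bearing CH2CO2tBu at C7 (drawn 7β, trans to OTBS) | O=C1[C@@H](CC(=O)OC(C)(C)C)[C@H](O[Si](C)(C)C(C)(C)C)C[C@@]2(CO[Si](c4ccccc4)(c5ccccc5)C(C)(C)C)[C@@H]3CC[C@]3(C(=O)OC(C)(C)C)[C@@H]12 | intermediate
15 | C6 enol triflate of 14 (C6=C7) | FC(F)(F)S(=O)(=O)OC1=C(CC(=O)OC(C)(C)C)[C@H](O[Si](C)(C)C(C)(C)C)C[C@@]2(CO[Si](c4ccccc4)(c5ccccc5)C(C)(C)C)[C@@H]3CC[C@]3(C(=O)OC(C)(C)C)[C@@H]12 | intermediate
16 | C6=C7 alkene with C7–CH2CO2tBu and 8α-OTBS | C1=C(CC(=O)OC(C)(C)C)[C@H](O[Si](C)(C)C(C)(C)C)C[C@@]2(CO[Si](c4ccccc4)(c5ccccc5)C(C)(C)C)[C@@H]3CC[C@]3(C(=O)OC(C)(C)C)[C@@H]12 | intermediate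
17 | 8α-allylic alcohol | C1=C(CC(=O)OC(C)(C)C)[C@H](O)C[C@@]2(CO[Si](c4ccccc4)(c5ccccc5)C(C)(C)C)[C@@H]3CC[C@]3(C(=O)OC(C)(C)C)[C@@H]12 | intermediate
18 | 8β-(4-nitrobenzoate) | C1=C(CC(=O)OC(C)(C)C)[C@@H](OC(=O)c6ccc(cc6)[N+](=O)[O-])C[C@@]2(CO[Si](c4ccccc4)(c5ccccc5)C(C)(C)C)[C@@H]3CC[C@]3(C(=O)OC(C)(C)C)[C@@H]12 | intermediate
19 | 8β-allylic alcohol | C1=C(CC(=O)OC(C)(C)C)[C@@H](O)C[C@@]2(CO[Si](c4ccccc4)(c5ccccc5)C(C)(C)C)[C@@H]3CC[C@]3(C(=O)OC(C)(C)C)[C@@H]12 | intermediate
20 | saturated 8β-hydroxy di-tert-butyl ester, C7–CH2CO2tBu α (trans to OH) | C1[C@H](CC(=O)OC(C)(C)C)[C@@H](O)C[C@@]2(CO[Si](c4ccccc4)(c5ccccc5)C(C)(C)C)[C@@H]3CC[C@]3(C(=O)OC(C)(C)C)[C@@H]12 | intermediate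
21 | hydroxy diacid from 20 | C1[C@H](CC(=O)O)[C@@H](O)C[C@@]2(CO[Si](c4ccccc4)(c5ccccc5)C(C)(C)C)[C@@H]3CC[C@]3(C(=O)O)[C@@H]12 | intermediate
22 | trans-fused C12→O8 γ-lactone with C4–CO2H | C1[C@@H]2CC(=O)O[C@H]2C[C@@]3(CO[Si](c5ccccc5)(c6ccccc6)C(C)(C)C)[C@@H]4CC[C@]4(C(=O)O)[C@@H]13 | intermediate
23 | trans-fused lactone with C4–CH2OH (C15 alcohol) | C1[C@@H]2CC(=O)O[C@H]2C[C@@]3(CO[Si](c5ccccc5)(c6ccccc6)C(C)(C)C)[C@@H]4CC[C@]4(CO)[C@@H]13 | intermediate
24 | (1(10)E,4Z,7R,8S)-14-(tert-butyldiphenylsilyloxy)-15-hydroxygermacra-1(10),4-dien-12,8-olide | C1C(=O)O[C@H]2C/C(CO[Si](c3ccccc3)(c4ccccc4)C(C)(C)C)=C\CC/C(CO)=C/C[C@H]12 | intermediate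
25 | 11-(dimethylaminomethyl) derivative of 24 (C11 epimers) | CN(C)CC1C(=O)O[C@H]2C/C(CO[Si](c3ccccc3)(c4ccccc4)C(C)(C)C)=C\CC/C(CO)=C/C[C@H]12 | intermediate
26 | trimethylammonium iodide of 25 | C[N+](C)(C)CC1C(=O)O[C@H]2C/C(CO[Si](c3ccccc3)(c4ccccc4)C(C)(C)C)=C\CC/C(CO)=C/C[C@H]12.[I-] | intermediate
27 | (1(10)E,4Z,7R,8S)-14-(tert-butyldiphenylsilyloxy)-15-hydroxygermacra-1(10),4,11(13)-trien-12,8-olide | C=C1C(=O)O[C@H]2C/C(CO[Si](c3ccccc3)(c4ccccc4)C(C)(C)C)=C\CC/C(CO)=C/C[C@H]12 | intermediate
28 | methyl (S)-3-hydroxy-2-methylpropanoate | COC(=O)[C@@H](C)CO | starting material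
29 | methyl (S)-3-(tert-butyldimethylsilyloxy)-2-methylpropanoate | COC(=O)[C@@H](C)CO[Si](C)(C)C(C)(C)C | intermediate
30 | (S)-3-(tert-butyldimethylsilyloxy)-2-methylpropanoic acid | OC(=O)[C@@H](C)CO[Si](C)(C)C(C)(C)C | intermediate
31 | O14-TBDPS, side-chain O-TBS bis-silyl ether of the target | C=C1C(=O)O[C@H]2C/C(CO[Si](c3ccccc3)(c4ccccc4)C(C)(C)C)=C\CC/C(COC(=O)[C@@H](C)CO[Si](C)(C)C(C)(C)C)=C/C[C@H]12 | intermediate
32 | CNP0241696.1, (1(10)E,4Z,7R,8S)-14-hydroxy-15-[(S)-3-hydroxy-2-methylpropanoyloxy]germacra-1(10),4,11(13)-trien-12,8-olide | C=C1C(=O)O[C@H]2C/C(CO)=C\CC/C(COC(=O)[C@@H](C)CO)=C/C[C@H]12 | target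

**Step count**

Total: 25 steps. Longest linear sequence: 21 steps (1–7, 10–21, 24, 25).

**Steps most likely to fail**

Step 20. At the temperature needed to cleave a bicyclo[2.2.0]hexane that carries no radical-stabilising group, the cis,trans-diene may go on to a Cope rearrangement to the divinylcyclohexane, or the diyl may cleave along C2–C3 instead of C5–C10. The fallback sets out from 22, in which the carboxyl group on C4 stabilises the diyl and the lactone lock is already in place, so the cycloreversion should run well below 200 °C (toluene, about 150 °C). This gives the cyclodecadienoic acid F1. Activation with isobutyl chloroformate and N-methylmorpholine (THF, −15 °C) gives the mixed carbonic anhydride F2, which is reduced in the same flask with NaBH4 in water; the lactone is not touched. The route is rejoined at 24.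

Step 11. The C6/C7 enolate may expel the β-silanolate (E1cB) to give the tricyclic enone, or exchange protons before it is alkylated. The fallback sets out from 13. Desilylation with HF·pyridine gives the β-hydroxy ketone F3. Its dianion (LDA, 2.2 equiv, −78 °C), in which the β-oxido group is no leaving group, is alkylated with tert-butyl bromoacetate anti to the oxido group to give the hydroxy keto diester F4. Resilylation (TBSCl, imidazole, DMF) rejoins the route at 14.

Step 15. On this hindered allylic alcohol the oxyphosphonium intermediate may eliminate to a diene or be attacked at C6 with allylic shift instead of undergoing inversion at C8. The fallback sets out from 17. Oxidation with MnO2 gives the enone F5. Reagent-controlled reduction with (R)-2-methyl-CBS-oxazaborolidine and BH3·SMe2 (toluene, −40 °C) delivers hydride to the α face, with the alkenyl carbon C7 as the large group. The route is rejoined at 19.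

Further compounds

F1 | step 20 | (1(10)E,4Z,7R,8S)-14-(tert-butyldiphenylsilyloxy)-12,8-olidogermacra-1(10),4-dien-15-oic acid | C1C(=O)O[C@H]2C/C(CO[Si](c3ccccc3)(c4ccccc4)C(C)(C)C)=C\CC/C(C(=O)O)=C/C[C@H]12
F2 | step 20 | isobutyl carbonic mixed anhydride of F1 | C1C(=O)O[C@H]2C/C(CO[Si](c3ccccc3)(c4ccccc4)C(C)(C)C)=C\CC/C(C(=O)OC(=O)OCC(C)C)=C/C[C@H]12
F3 | step 11 | 8α-hydroxy tricyclic keto ester (13 without TBS) | O=C1C[C@H](O)C[C@@]2(CO[Si](c4ccccc4)(c5ccccc5)C(C)(C)C)[C@@H]3CC[C@]3(C(=O)OC(C)(C)C)[C@@H]12
F4 | step 11 | 8α-hydroxy-7β-(tert-butoxycarbonylmethyl) tricyclic keto ester | O=C1[C@@H](CC(=O)OC(C)(C)C)[C@H](O)C[C@@]2(CO[Si](c4ccccc4)(c5ccccc5)C(C)(C)C)[C@@H]3CC[C@]3(C(=O)OC(C)(C)C)[C@@H]12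
F5 | step 15 | tricyclic C8 enone (C8=O, C6=C7, C7–CH2CO2tBu) | C1=C(CC(=O)OC(C)(C)C)C(=O)C[C@@]2(CO[Si](c4ccccc4)(c5ccccc5)C(C)(C)C)[C@@H]3CC[C@]3(C(=O)OC(C)(C)C)[C@@H]12
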